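**Retrosynthetic overview**
- The hydroxy-methoxy-quinone is unmasked last from a 3,4-dimethoxycatechol. Which two oxygens are free in that arene fixes the OH/OMe regiochemistry.
- Key disconnection: side-chain bond C12'–C13' (between prenyl units 3 and 4). A sulfonyl-stabilised allyl carbanion (polarity-reversed allyl) on the ring-bearing C15 piece attacks (2E,6E)-farnesyl bromide, and the sulfone is excised in the same flask.
- Ring–C1' bond: Friedel–Crafts allylation of the catechol at its only free ring carbon by a C15 allylic acetate that already carries the terminal sulfone.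
- The C15 sulfone comes from farnesyl acetate by terminal (E)-selective allylic oxidation, then OH to Br to SO2Tol. The catechol comes from 2,3,4-trimethoxy-6-methylbenzaldehyde by ortho-demethylation and Dakin oxidation.
- Rings: none is built. The purchased benzene ring becomes the quinone ring in the final step.

Assumption: the target has no stereocentre, so "single enantiomer" is read as the single geometric isomer drawn, with all five stereodefined side-chain alkenes E.

Notation: ring atoms use ubiquinone numbering (C1 carbonyl next to the side-chain carbon C6, C2 OMe, C3 OH, C4 carbonyl, C5 methyl). Side-chain atoms carry primes. Tol = 4-methylphenyl; dppp = Ph2P(CH2)3PPh2.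

**Route**

Step 1
Reactants: 1 2,3,4-trimethoxy-6-methylbenzaldehyde
Product: 3 2-hydroxy-3,4-dimethoxy-6-methylbenzaldehyde, via aryloxydichloroborane chelate 2 (not isolated)
Conditions: BCl3 (1.1 equiv), CH2Cl2, −10 °C to rt, 2 h; aqueous work-up
Reagents that add atoms: none
Why: Chelation-directed Lewis-acid ether cleavage: BCl3 bound to the aldehyde oxygen removes only the methyl of the ortho methoxy group through a six-membered chelate, leaving the two remote methoxy groups untouched.

Step 2
Reactants: 3 2-hydroxy-3,4-dimethoxy-6-methylbenzaldehyde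
Product: 5 3,4-dimethoxy-6-methylbenzene-1,2-diol, via aryl formate 4 (not isolated)
Conditions: H2O2 (6% aq, 1.2 equiv), NaOH (1.0 equiv), H2O, N2, 40 °C, 1 h; saturate with NaCl, extract (EtOAc, degassed)
Reagents that add atoms: hydrogen peroxide, OO
Why: Dakin oxidation (the conditions that convert o-vanillin to 3-methoxycatechol): hydroperoxide adds to the aldehyde, aryl migration gives the formate and its saponification gives the catechol, whose two free OH groups are O3 and O4 of the target ring.

Step 3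
Reactants: 6 (2E,6E)-farnesyl acetate
Product: 7 (2E,6E,10E)-12-hydroxy-3,7,11-trimethyldodeca-2,6,10-trien-1-yl acetate
Conditions: SeO2 (0.1 equiv), t-BuOOH (70% aq, 3 equiv), salicylic acid (0.1 equiv), CH2Cl2, rt, 24–40 h; chromatography (recover 6)
Reagents that add atoms: tert-butyl hydroperoxide, CC(C)(C)OO (oxygen, relayed through SeO2)
Why: Sharpless catalytic SeO2 allylic oxidation (ene reaction then [2,3]-sigmatropic shift) attacks the terminal, most electron-rich trisubstituted alkene at its (E)-methyl group, so the CH2OH is formed with 10E geometry and the 2E and 6E alkenes are untouched.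

Step 4
Reactants: 7 (2E,6E,10E)-12-hydroxy-3,7,11-trimethyldodeca-2,6,10-trien-1-yl acetate
Product: 9 (2E,6E,10E)-3,7,11-trimethyl-12-(4-methylbenzenesulfonyl)dodeca-2,6,10-trien-1-yl acetate, via allylic bromide 8 (not isolated)
Conditions: CBr4 (1.1 equiv), PPh3 (1.1 equiv), CH2Cl2, 0 °C, 30 min; then TolSO2Na (1.5 equiv), n-Bu4NI (5 mol %), DMF, rt, 6 h
Reagents that add atoms: sodium p-toluenesulfinate, Cc1ccc(cc1)S(=O)[O-].[Na+]
Why: Appel bromination followed by SN2 S-alkylation of the sulfinate at the primary allylic carbon; neither event touches the alkene, so 10E is retained, and the primary allylic acetate is inert to both reagents.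

Step 5
Reactants: 5 3,4-dimethoxy-6-methylbenzene-1,2-diol; 9 (2E,6E,10E)-3,7,11-trimethyl-12-(4-methylbenzenesulfonyl)dodeca-2,6,10-trien-1-yl acetate
Product: 10 3,4-dimethoxy-6-methyl-5-[(2E,6E,10E)-3,7,11-trimethyl-12-(4-methylbenzenesulfonyl)dodeca-2,6,10-trien-1-yl]benzene-1,2-diol
Conditions: 5 (2.0 equiv, excess recovered), BF3·OEt2 (0.5 equiv), dioxane, rt, Ar, 6 h; chromatography, then crystallisation or AgNO3-impregnated silica to remove the minor 2'Z isomer
Reagents that add atoms: none
Why: Friedel–Crafts allylation: the (E)-allyl cation from the primary acetate is captured at its primary terminus by the only unsubstituted ring carbon (para to the O3 hydroxyl) with mainly retained 2'E geometry, there is no ortho OH to close a chroman, and the electron-poor sulfonyl-bearing terminus stays out of the reaction.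

Step 6
Reactants: 10 3,4-dimethoxy-6-methyl-5-[(2E,6E,10E)-3,7,11-trimethyl-12-(4-methylbenzenesulfonyl)dodeca-2,6,10-trien-1-yl]benzene-1,2-diol; 11 (2E,6E)-farnesyl bromide
Product: 15 5-[(2E,6E,10E,14E,18E)-3,7,11,15,19,23-hexamethyltetracosa-2,6,10,14,18,22-hexaen-1-yl]-3,4-dimethoxy-6-methylbenzene-1,2-diol, via trilithio sulfonyl carbanion 12 (not isolated), via sulfone dilithium catecholate 13 (not isolated), via desulfonylated dilithium catecholate 14 (not isolated)
Conditions: n-BuLi (3.05 equiv), THF/DMPU (6:1), −78 °C, 30 min; 11 (1.0 equiv), −78 °C, 2 h; then LiBHEt3 (3 equiv), then PdCl2(dppp) (5 mol %), −78 to 0 °C, 3 h; AcOH quench, degassed work-up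
Reagents that add atoms: none
Why: Biellmann–Julia sulfone alkylation with polarity reversal: the sulfonyl-stabilised allyl carbanion turns C12' (the electrophilic bromide carbon in 8) into a nucleophile that displaces bromide from C1 of 11 by SN2, joining two carbons that are both normally allylic electrophiles while the two lithium phenoxides remain poorly nucleophilic spectators at −78 °C, and zerovalent palladium (formed from PdCl2(dppp) and hydride) then ionises the allylic sulfone and delivers hydride to the carbon that carried sulfur, so the 10'E alkene stays in place and the racemic C12' stereocentre created in 13 is erased.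

Step 7
Reactants: 15 5-[(2E,6E,10E,14E,18E)-3,7,11,15,19,23-hexamethyltetracosa-2,6,10,14,18,22-hexaen-1-yl]-3,4-dimethoxy-6-methylbenzene-1,2-diol
Product: 17 3-demethylubiquinone-6 [2-[(2E,6E,10E,14E,18E)-3,7,11,15,19,23-hexamethyltetracosa-2,6,10,14,18,22-hexaen-1-yl]-5-hydroxy-6-methoxy-3-methylcyclohexa-2,5-diene-1,4-dione], via ortho-quinone 16 (not isolated)
Conditions: (NH4)2Ce(NO3)6 (2.2 equiv), MeCN/CH2Cl2/H2O (4:1:1), 0 °C, 20 min, then rt, 1 h
Reagents that add atoms: water, O
Why: Oxidative demethylation: two-electron oxidation of the catechol by tetravalent cerium gives the 5,6-dimethoxy-ortho-quinone, whose methoxy group on ring carbon C1 is the beta position of a vinylogous ester and is hydrolysed by addition–elimination of water in the acidic medium, and tautomerisation to the more stable 2-hydroxy-1,4-quinone keeps the inner C2 methoxy group and the C3 hydroxyl exactly as in the target.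

**Compound list**

1 | 2,3,4-trimethoxy-6-methylbenzaldehyde | O=Cc1c(C)cc(OC)c(OC)c1OC | starting material
2 | dichloro(2-formyl-5,6-dimethoxy-3-methylphenoxy)borane chelate (not isolated) | O=Cc1c(C)cc(OC)c(OC)c1OB(Cl)Cl | intermediate
3 | 2-hydroxy-3,4-dimethoxy-6-methylbenzaldehyde | O=Cc1c(C)cc(OC)c(OC)c1O | intermediate
4 | 2-hydroxy-3,4-dimethoxy-6-methylphenyl formate (not isolated) | O=COc1c(C)cc(OC)c(OC)c1O | intermediate
5 | 3,4-dimethoxy-6-methylbenzene-1,2-diol | Cc1cc(OC)c(OC)c(O)c1O | intermediate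
6 | (2E,6E)-farnesyl acetate | CC(=O)OC/C=C(\C)CC/C=C(\C)CCC=C(C)C | starting material
7 | (2E,6E,10E)-12-hydroxy-3,7,11-trimethyldodeca-2,6,10-trien-1-yl acetate | CC(=O)OC/C=C(\C)CC/C=C(\C)CC/C=C(\C)CO | intermediate
8 | (2E,6E,10E)-12-bromo-3,7,11-trimethyldodeca-2,6,10-trien-1-yl acetate (not isolated) | CC(=O)OC/C=C(\C)CC/C=C(\C)CC/C=C(\C)CBr | intermediate
9 | (2E,6E,10E)-3,7,11-trimethyl-12-(4-methylbenzenesulfonyl)dodeca-2,6,10-trien-1-yl acetate | CC(=O)OC/C=C(\C)CC/C=C(\C)CC/C=C(\C)CS(=O)(=O)c1ccc(C)cc1 | intermediate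
10 | 3,4-dimethoxy-6-methyl-5-[(2E,6E,10E)-3,7,11-trimethyl-12-(4-methylbenzenesulfonyl)dodeca-2,6,10-trien-1-yl]benzene-1,2-diol | Cc1c(O)c(O)c(OC)c(OC)c1C/C=C(\C)CC/C=C(\C)CC/C=C(\C)CS(=O)(=O)c1ccc(C)cc1 | intermediate
11 | (2E,6E)-farnesyl bromide | BrC/C=C(\C)CC/C=C(\C)CCC=C(C)C | starting material
12 | trilithium salt of 10 (two phenoxides, carbanion at C12'; not isolated) | [Li+].[Li+].[Li+].Cc1c([O-])c([O-])c(OC)c(OC)c1C/C=C(\C)CC/C=C(\C)CC/C=C(\C)[CH-]S(=O)(=O)c1ccc(C)cc1 | intermediate
13 | dilithium 5-[(2E,6E,10E,14E,18E)-3,7,11,15,19,23-hexamethyl-12-(4-methylbenzenesulfonyl)tetracosa-2,6,10,14,18,22-hexaen-1-yl]-3,4-dimethoxy-6-methylbenzene-1,2-diolate (racemic at C12'; not isolated) | [Li+].[Li+].Cc1c([O-])c([O-])c(OC)c(OC)c1C/C=C(\C)CC/C=C(\C)CC/C=C(\C)C(C/C=C(\C)CC/C=C(\C)CCC=C(C)C)S(=O)(=O)c1ccc(C)cc1 | intermediate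
14 | dilithium 5-[(2E,6E,10E,14E,18E)-3,7,11,15,19,23-hexamethyltetracosa-2,6,10,14,18,22-hexaen-1-yl]-3,4-dimethoxy-6-methylbenzene-1,2-diolate (not isolated) | [Li+].[Li+].Cc1c([O-])c([O-])c(OC)c(OC)c1C/C=C(\C)CC/C=C(\C)CC/C=C(\C)CC/C=C(\C)CC/C=C(\C)CCC=C(C)C | intermediate
15 | 5-[(2E,6E,10E,14E,18E)-3,7,11,15,19,23-hexamethyltetracosa-2,6,10,14,18,22-hexaen-1-yl]-3,4-dimethoxy-6-methylbenzene-1,2-diol | Cc1c(O)c(O)c(OC)c(OC)c1C/C=C(\C)CC/C=C(\C)CC/C=C(\C)CC/C=C(\C)CC/C=C(\C)CCC=C(C)C | intermediate
16 | 4-[(2E,6E,10E,14E,18E)-3,7,11,15,19,23-hexamethyltetracosa-2,6,10,14,18,22-hexaen-1-yl]-5,6-dimethoxy-3-methylcyclohexa-3,5-diene-1,2-dione (not isolated) | COC1=C(OC)C(=O)C(=O)C(C)=C1C/C=C(\C)CC/C=C(\C)CC/C=C(\C)CC/C=C(\C)CC/C=C(\C)CCC=C(C)C | intermediate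
17 | 3-demethylubiquinone-6 | COC1=C(O)C(=O)C(C)=C(C/C=C(\C)CC/C=C(\C)CC/C=C(\C)CC/C=C(\C)CC/C=C(\C)CCC=C(C)C)C1=O | target

**Totals and risk**

Total step count: 7. Longest linear sequence: 5 steps (6 → 7 → 9 → 10 → 15 → 17; the branch 1 → 3 → 5 → 10 → 15 → 17 is equally long).

The step most likely to fail is step 6. The dilithium catecholate may precipitate or be O-allylated, and running the palladium-mediated hydride desulfonylation on that salt in the alkylation flask is untested. Hydride delivery could also give some alkene-transposed isomer, because both termini of the allyl unit are secondary. The fallback sets out from 9 and makes the chain before the ring is attached. Methanolysis (K2CO3, MeOH) gives (2E,6E,10E)-3,7,11-trimethyl-12-(4-methylbenzenesulfonyl)dodeca-2,6,10-trien-1-ol F1. Two equivalents of n-BuLi (THF/DMPU, −78 °C) convert it into its dilithio alkoxide–carbanion F2, which is alkylated by 11 at carbon to give (2E,6E,10E,14E,18E)-3,7,11,15,19,23-hexamethyl-12-(4-methylbenzenesulfonyl)tetracosa-2,6,10,14,18,22-hexaen-1-ol F3. PdCl2(dppp)/LiBHEt3 then gives all-E hexaprenol F4. BF3·OEt2-promoted Friedel–Crafts allylation of 5 with F4 comes back to the route at 15.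

Next is step 5. The allyl cation can cyclise onto the 6',7'-alkene, partial loss of 2'E geometry is expected, and the catechol can be oxidised or tied up by boron. The fallback sets out from 5 and replaces the cationic bond formation by a stereoretentive palladium-catalysed allyl–aryl coupling. MOMCl/i-Pr2NEt gives 1,2-dimethoxy-3,4-bis(methoxymethoxy)-5-methylbenzene F5. NBS in MeCN brominates the only free ring position to give 1-bromo-2,3-dimethoxy-4,5-bis(methoxymethoxy)-6-methylbenzene F6. Bromine–lithium exchange (n-BuLi, THF, −78 °C) gives the aryllithium F7, and ZnCl2 gives the arylzinc chloride F8. Pd(PPh3)4 couples F8 with the allylic acetate 9 at its primary terminus with retention of 2'E, giving the bis(methoxymethyl) ether of 10 F9. Catalytic HCl in MeOH at 40 °C removes both acetals and returns to the route at 10.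

Third is step 7. The intermediate ortho-quinone 16 carries an allylic CH2 para to a carbonyl and can tautomerise to a quinone methide before the vinylogous ester is hydrolysed, and over-oxidation of the electron-rich ring is possible. The fallback sets out from 15 and avoids a free ortho-quinone. Ketalisation with 2,2-dimethoxypropane and catalytic pyridinium p-toluenesulfonate gives 5-[(2E,6E,10E,14E,18E)-3,7,11,15,19,23-hexamethyltetracosa-2,6,10,14,18,22-hexaen-1-yl]-6,7-dimethoxy-2,2,4-trimethyl-1,3-benzodioxole F10. Its para-related O1 methyl ether and O4 ketal oxygen undergo oxidative dealkylation with (NH4)2Ce(NO3)6 in aqueous MeCN. The ketal carbon leaves as acetone and frees the O3 hydroxyl, which returns to the route at 17.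

**Further compounds**

F1 | step 6 | (2E,6E,10E)-3,7,11-trimethyl-12-(4-methylbenzenesulfonyl)dodeca-2,6,10-trien-1-ol | OC/C=C(\C)CC/C=C(\C)CC/C=C(\C)CS(=O)(=O)c1ccc(C)cc1
F2 | step 6 | dilithio alkoxide–carbanion of F1 | [Li+].[Li+].[O-]C/C=C(\C)CC/C=C(\C)CC/C=C(\C)[CH-]S(=O)(=O)c1ccc(C)cc1
F3 | step 6 | (2E,6E,10E,14E,18E)-3,7,11,15,19,23-hexamethyl-12-(4-methylbenzenesulfonyl)tetracosa-2,6,10,14,18,22-hexaen-1-ol (racemic at C12) | OC/C=C(\C)CC/C=C(\C)CC/C=C(\C)C(C/C=C(\C)CC/C=C(\C)CCC=C(C)C)S(=O)(=O)c1ccc(C)cc1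
F4 | step 6 | (2E,6E,10E,14E,18E)-3,7,11,15,19,23-hexamethyltetracosa-2,6,10,14,18,22-hexaen-1-ol (all-E hexaprenol) | OC/C=C(\C)CC/C=C(\C)CC/C=C(\C)CC/C=C(\C)CC/C=C(\C)CCC=C(C)C
F5 | step 5 | 1,2-dimethoxy-3,4-bis(methoxymethoxy)-5-methylbenzene | Cc1cc(OC)c(OC)c(OCOC)c1OCOC
F6 | step 5 | 1-bromo-2,3-dimethoxy-4,5-bis(methoxymethoxy)-6-methylbenzene | Cc1c(Br)c(OC)c(OC)c(OCOC)c1OCOC
F7 | step 5 | [2,3-dimethoxy-4,5-bis(methoxymethoxy)-6-methylphenyl]lithium | [Li]c1c(C)c(OCOC)c(OCOC)c(OC)c1OC
F8 | step 5 | chloro[2,3-dimethoxy-4,5-bis(methoxymethoxy)-6-methylphenyl]zinc | Cl[Zn]c1c(C)c(OCOC)c(OCOC)c(OC)c1OC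
F9 | step 5 | 1,2-dimethoxy-3,4-bis(methoxymethoxy)-5-methyl-6-[(2E,6E,10E)-3,7,11-trimethyl-12-(4-methylbenzenesulfonyl)dodeca-2,6,10-trien-1-yl]benzene | Cc1c(OCOC)c(OCOC)c(OC)c(OC)c1C/C=C(\C)CC/C=C(\C)CC/C=C(\C)CS(=O)(=O)c1ccc(C)cc1
F10 | step 7 | 5-[(2E,6E,10E,14E,18E)-3,7,11,15,19,23-hexamethyltetracosa-2,6,10,14,18,22-hexaen-1-yl]-6,7-dimethoxy-2,2,4-trimethyl-1,3-benzodioxole | COc1c(OC)c(C/C=C(\C)CC/C=C(\C)CC/C=C(\C)CC/C=C(\C)CC/C=C(\C)CCC=C(C)C)c(C)c2OC(C)(C)Oc12
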